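**Retrosynthetic overview**
1. Labels: ring B is the central benzene (atoms B1 to B6); ring D is the dihydrofuran O–D2–D3 fused at B1/B6 and ring E the dihydrofuran O–E2–E3 fused at B3/B4; the seven-membered ring is B4, B5, C7 (CH2), C8 (CH–aryl), C1, C6, E3; ring C is C1 to C6.
2. The strategy rests on ring C: a resorcinol whose adjacent carbons C1 and C6 both lie in the seven-membered ring, with oxygen on C2 and C4 and CH at C3 and C5. Ring C is therefore made last, from cycloheptenyl diazomethyl ketone 37 and ethoxyacetylene (C6–C5, C5–C4, C3–C2 and C2–C1 formed in one operation); BBr3 then frees all phenols.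
3. 37 comes from methyl ketone 34 by diazo transfer; 34 from cycloheptene ester 32; 32 from ring-closing metathesis of an acrylate on E3 with a vinyl group on C8.
4. C8 is set by an Evans alkylation of the ring B benzylic bromide; both dihydrofurans come from rhodium-carbene C–H insertions into the two 4-methoxybenzyl ethers of dibromide 5, each followed by epimerisation to trans.
5. Ring order: ring B (bought), ring D, ring E, seven-membered ring, ring C.

Key step: step 22

Assumption: the absolute sense of induction of Rh2(R-PTAD)4 (step 5, D3) and of Rh2(S-PTTL)4 (step 8, E2) is taken by analogy with simpler benzyl aryl ethers; if either proves opposite, the mirror-image catalyst is used in that step.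

Abbreviations: PMB = 4-methoxybenzyl; TIPS = tri(propan-2-yl)silyl; Rh2(R-PTAD)4 = Rh2[(R)-O2CCH(1-adamantyl)N(phthaloyl)]4; Rh2(S-PTTL)4 = Rh2[(S)-O2CCH(t-Bu)N(phthaloyl)]4; p-ABSA = 4-acetamidobenzenesulfonyl azide.

**Route**

Step 1
Reactants: 1 3,5-dihydroxybenzyl alcohol; 2 4-methoxybenzyl chloride
Product: 3 [3,5-bis(4-methoxybenzyloxy)phenyl]methanol
Conditions: 2 (2.2 equiv), K2CO3, n-Bu4NI (cat.), DMF, 60 °C
Reagents that add atoms: none
Why: Williamson etherification in which K2CO3 ionises only the two phenols, so the benzylic alcohol stays free; the two benzylic CH2 groups are the future D2 and E2.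

Step 2
Reactants: 3
Product: 4 [2,6-dibromo-3,5-bis(4-methoxybenzyloxy)phenyl]methanol
Conditions: NBS (2.05 equiv), MeCN, 0 °C
Reagents that add atoms: N-bromosuccinimide, O=C1CCC(=O)N1Br
Why: Electrophilic aromatic bromination should go to B4 and B6, each para to one ether oxygen and ortho to the other, ahead of the position between the two oxygens and of the less activated anisyl rings.

Step 3
Reactants: 4
Product: 5 TIPS ether of 4
Conditions: TIPSOTf, 2,6-lutidine, CH2Cl2, 0 °C
Reagents that add atoms: tri(propan-2-yl)silyl trifluoromethanesulfonate, CC(C)[Si](OS(=O)(=O)C(F)(F)F)(C(C)C)C(C)C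
Why: Silylation of the primary alcohol; the bulky TIPS group is chosen to resist 1,4 oxygen-to-carbon silyl migration onto the ortho aryllithium of step 4 and the acid of step 10, and it masks the hydroxyl and screens its oxygen from the carbenes of steps 5 and 8 (no O–H insertion, little oxonium ylide formation).

Step 4
Reactants: 5 TIPS ether; 6 3,5-dimethoxybenzonitrile
Product: 9 diaryl ketone hydrazone, via aryllithium 7 (not isolated), via N–H ketimine 8 (not isolated)
Conditions: t-BuLi (2.0 equiv), Et2O, −78 °C; 6, −78 → −20 °C; MeOH; then N2H4 (anhydrous, THF), AcOH (cat.), EtOH, 60 °C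
Reagents that add atoms: hydrazine, NN
Why: Bromine–lithium exchange of one of the two equivalent bromides, addition of the aryllithium to the nitrile, and transimination of the N–H ketimine by hydrazine (ammonia leaves) should give the hydrazone without a condensation on a di-ortho-substituted diaryl ketone.

Step 5
Reactants: 9 hydrazone
Product: 11 cis dihydrobenzofuran bromide, via diaryldiazomethane 10 (not isolated)
Conditions: MnO2 (8 equiv), CH2Cl2, 0 °C; then Rh2(R-PTAD)4 (1 mol%), 0 °C → rt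
Reagents that add atoms: none
Why: Dehydrogenation of the hydrazone gives a donor/donor diazo compound whose rhodium carbene undergoes enantioselective 1,5 C–H insertion into the only OCH2Ar group within reach, closing ring D; the chiral carboxylate ligands set D3 (R) and the insertion delivers the cis (D2 S, D3 R) ring.

Step 6
Reactants: 11 cis dihydrobenzofuran bromide; 12 methyl bromoacetate
Product: 13 methyl arylacetate
Conditions: 12, Zn (TMSCl-activated), THF, rt, giving BrZnCH2CO2Me; then 11, Pd2(dba)3 (2.5 mol%), XPhos (10 mol%), THF, 65 °C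
Reagents that add atoms: none
Why: Negishi-type cross-coupling of the remaining aryl bromide with the Reformatsky reagent; the bulky biarylphosphine is needed for oxidative addition of zerovalent palladium and for reductive elimination at the di-ortho-substituted position, and the neutral zinc enolate leaves the silyl ether and ring D alone.

Step 7
Reactants: 13 methyl arylacetate
Product: 14 methyl aryldiazoacetate
Conditions: p-ABSA, DBU, MeCN, 0 °C → rt
Reagents that add atoms: 4-acetamidobenzenesulfonyl azide, CC(=O)Nc1ccc(cc1)S(=O)(=O)N=[N+]=[N-]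
Why: Regitz diazo transfer to the benzylic ester α-carbon, the only acidic C–H position in the molecule.

Step 8
Reactants: 14 methyl aryldiazoacetate
Product: 16 trans methyl ester of ring E, via cis ester 15 (not isolated)
Conditions: Rh2(S-PTTL)4 (1 mol%), toluene, −60 °C → rt; then NaOMe (0.3 equiv), MeOH/THF, rt
Reagents that add atoms: none
Why: Donor/acceptor carbene 1,5 C–H insertion into the second OCH2Ar group should close ring E as the cis ester with catalyst-set E2 (R), and methoxide then epimerises only E3 (α to the ester) to the more stable trans (E2 R, E3 R) ring.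

Step 9
Reactants: 16 trans methyl ester
Product: 18 terminal alkyne, via aldehyde 17 (not isolated)
Conditions: i-Bu2AlH (1.1 equiv), CH2Cl2, −78 °C; MeOH; then K2CO3, MeC(O)C(N2)P(O)(OMe)2, MeOH, 0 °C → rt
Reagents that add atoms: dimethyl (1-diazo-2-oxopropyl)phosphonate, COP(=O)(OC)C(=[N+]=[N-])C(C)=O
Why: Partial reduction to the aldehyde followed in the same flask by Ohira–Bestmann (Seyferth–Gilbert) homologation makes the aldehyde carbon the future C6; E3 is epimerisable at the aldehyde stage but trans is the thermodynamic arrangement and should be kept.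

Step 10
Reactants: 18 terminal alkyne
Product: 19 all-trans alkyne
Conditions: CF3CO2H (10 equiv), CH2Cl2, 0 °C
Reagents that add atoms: none
Why: Acid-mediated epimerisation: reversible heterolysis of the D2–O bond to a 4-methoxybenzylic cation and reclosure should turn the cis ring D into the more stable trans (D2 R, D3 R) ring by inverting D2 while catalyst-set D3 is kept; ring E is already trans, and the step is placed here because no acid-labile PMB ether is left.

Step 11
Reactants: 19 all-trans alkyne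
Product: 20 benzylic alcohol
Conditions: n-Bu4NF, THF, 0 °C
Reagents that add atoms: none
Why: Fluoride-mediated desilylation; the terminal alkyne and both dihydrofurans are inert to it.

Step 12
Reactants: 20 benzylic alcohol
Product: 21 benzylic bromide
Conditions: CBr4, PPh3, CH2Cl2, 0 °C; used at once
Reagents that add atoms: tetrabromomethane, BrC(Br)(Br)Br
Why: Appel bromination under neutral conditions, so the acid-sensitive benzylic C–O bonds of rings D and E are not ionised; the bromide is taken on directly to avoid Friedel–Crafts self-alkylation of the neighbouring dimethoxyphenyl ring.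

Step 13
Reactants: 22 2,4-dimethoxyphenylacetic acid; 23 (S)-4-benzyl-1,3-oxazolidin-2-one
Product: 25 N-acyl oxazolidinone, via mixed anhydride 24 (not isolated)
Conditions: t-BuCOCl, Et3N, THF, −20 °C; then 23, LiCl, rt
Reagents that add atoms: none
Why: N-acylation of the Evans auxiliary through the mixed pivalic anhydride, which is attacked at the less hindered arylacetyl carbonyl.

Step 14
Reactants: 21 benzylic bromide; 25 N-acyl oxazolidinone
Product: 27 alkylated imide, via sodium enolate 26 (not isolated)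
Conditions: 25 (1.5 equiv), NaN(SiMe3)2 (1.45 equiv), THF, −78 °C; then 21, n-Bu4NI (cat.), −78 → −20 °C
Reagents that add atoms: none
Why: Evans asymmetric alkylation: the chelated (Z)-enolate is alkylated on the face away from the auxiliary benzyl group, which sets C8 as (S); base is kept below the imide so the terminal alkyne is not deprotonated.

Step 15
Reactants: 27 alkylated imide
Product: 28 primary alcohol
Conditions: LiBH4, MeOH (1.1 equiv), THF, 0 °C
Reagents that add atoms: none
Why: Reductive cleavage of the imide by borohydride releases the auxiliary and the primary alcohol without touching C8 or the alkyne.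

Step 16
Reactants: 28 primary alcohol
Product: 29 α-aryl aldehyde
Conditions: Dess–Martin periodinane, NaHCO3, CH2Cl2, 0 °C
Reagents that add atoms: none
Why: Dess–Martin oxidation under buffered, non-basic conditions keeps the enolisable C8 centre intact; the aldehyde is used directly.

Step 17
Reactants: 29 α-aryl aldehyde
Product: 30 enyne
Conditions: Ph3PCH3Br (1.6 equiv), KN(SiMe3)2 (1.5 equiv), THF, −78 → 0 °C
Reagents that add atoms: methyltriphenylphosphonium bromide, C[P+](c1ccccc1)(c1ccccc1)c1ccccc1.[Br-]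
Why: Wittig methylenation by addition of the aldehyde to pre-formed salt-free ylide at low temperature, where carbonyl addition should outrun enolisation at C8; the ylide is too weak a base to deprotonate the terminal alkyne.

Step 18
Reactants: 30 enyne
Product: 31 acrylate diene
Conditions: Pd(OAc)2 (2 mol%), 2-(diphenylphosphino)pyridine, MeSO3H (cat.), CO (10 bar), MeOH (10 equiv), toluene, 50 °C
Reagents that add atoms: carbon monoxide, [C-]#[O+]; methanol, CO
Why: Palladium-catalysed Markovnikov hydromethoxycarbonylation of the terminal alkyne on E3 gives the 2-substituted acrylate; the alkyne reacts far faster than the alkene, and methanol is limited so the acid co-catalyst does not solvolyse the benzylic C–O bonds of rings D and E.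

Step 19
Reactants: 31 acrylate diene
Product: 32 cycloheptene methyl ester
Conditions: second-generation Grubbs catalyst RuCl2(=CHPh)(PCy3)(H2IMes) (10 mol%), 1,4-benzoquinone (20 mol%), toluene, 80 °C
Reagents that add atoms: none
Why: Ring-closing olefin metathesis: the catalyst loads on the monosubstituted alkene at C8 and closes onto the 1,1-disubstituted acrylate to give the trisubstituted C1=C6 alkene of the seven-membered ring, helped by the two ring fusions that hold the arms together; benzoquinone suppresses ruthenium hydride migration of the allylic, benzylic alkene.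

Step 20
Reactants: 32 cycloheptene methyl ester
Product: 34 methyl ketone, via Weinreb amide 33 (not isolated)
Conditions: MeNH(OMe)·HCl (1.6 equiv), i-PrMgCl (3.2 equiv), THF, −20 → 0 °C; then MeMgBr (3 equiv), 0 °C → rt
Reagents that add atoms: methylmagnesium bromide, C[Mg]Br
Why: Ester to ketone through the Weinreb amide: the magnesium amide of N,O-dimethylhydroxylamine converts the ester into 33, whose chelated adduct with MeMgBr collapses to the ketone only on work-up, so no tertiary alcohol forms.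

Step 21
Reactants: 34 methyl ketone
Product: 37 diazomethyl ketone, via lithium enolate 35 (not isolated), via trifluoroacetyl ketone 36 (not isolated)
Conditions: LiN(SiMe3)2 (1.1 equiv), THF, −78 °C; CF3CO2CH2CF3 (1.2 equiv); aq HCl work-up; then MeSO2N3, Et3N, H2O (1 equiv), MeCN, rt
Reagents that add atoms: methanesulfonyl azide, CS(=O)(=O)N=[N+]=[N-]
Why: Detrifluoroacetylative diazo transfer: kinetic deprotonation of the methyl group (faster than the γ-position at C8), trifluoroacetylation, and diazo transfer with loss of the trifluoroacetyl group give the α'-diazo enone without exposing the conjugated alkene to diazomethane, which is why the acid chloride route is avoided.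

Step 22
Reactants: 37 diazomethyl ketone; 38 ethoxyacetylene
Product: 43 ring C phenol hexamethyl monoethyl ether, via vinylketene 39 (not isolated), via cyclobutenone 40 (not isolated), via dienylketene 41 (not isolated), via cyclohexadienone 42 (not isolated)
Conditions: 38 (3 equiv), ClCH2CH2Cl, hν (300 nm, Pyrex), rt; then 80 °C
Reagents that add atoms: none
Why: Photochemical Wolff rearrangement of 37 (loss of N2, 1,2-shift of C6) gives vinylketene 39, whose electrophilic ketene carbon bonds to the unsubstituted, nucleophilic carbon of 38 in a [2+2] cycloaddition to give 4-alkenylcyclobutenone 40. 4π electrocyclic opening then gives dienylketene 41, thermal disrotatory 6π electrocyclisation onto C1 gives cyclohexadienone 42, and tautomerisation gives phenol 43; this is the Danheiser benzannulation in its diazo ketone form, established for cycloalkenyl diazomethyl ketones and alkoxyacetylenes. Ring C is the only ring that remains closed, by the 6π electrocyclisation, and the four new ring bonds are C6–C5 (Wolff shift), C5–C4 and C3–C2 ([2+2]) and C2–C1 (6π). No stereocentre is formed or touched: the sp3 centres of 40 and 42 are transient, C8 and E3 carry no hydrogen that is acidic under neutral photolysis, and the ring alkene holds C8 trans to the ketene arm so no 1,5-hydrogen shift can drain 39. The one selectivity needed is the orientation of the [2+2] step, fixed by ketene and ynol ether polarity; it places OH on C2 next to C1 and OEt on C4 para to C1, so the two ring C oxygens need no separate differentiation.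

Step 23
Reactants: 43 ring C phenol hexamethyl monoethyl ether
Product: 44 target CNP0154047.2
Conditions: BBr3 (20 equiv), CH2Cl2, −78 °C → rt; MeOH, then H2O
Reagents that add atoms: none
Why: Lewis-acid cleavage of the six methyl ethers and the ethyl ether; rings D and E are already the thermodynamic trans isomers, so any reversible opening at D2 or E2 should return the same configuration, and D3, E3 and C8 are not ionisable.

**Compound list**

1 | 3,5-dihydroxybenzyl alcohol | OCc1cc(O)cc(O)c1 | starting material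
2 | 4-methoxybenzyl chloride | COc1ccc(CCl)cc1 | starting material
3 | [3,5-bis(4-methoxybenzyloxy)phenyl]methanol | OCc1cc(OCc2ccc(OC)cc2)cc(OCc2ccc(OC)cc2)c1 | intermediate
4 | [2,6-dibromo-3,5-bis(4-methoxybenzyloxy)phenyl]methanol | OCc1c(Br)c(OCc2ccc(OC)cc2)cc(OCc2ccc(OC)cc2)c1Br | intermediate
5 | {[2,6-dibromo-3,5-bis(4-methoxybenzyloxy)phenyl]methoxy}tri(propan-2-yl)silane | CC(C)[Si](OCc1c(Br)c(OCc2ccc(OC)cc2)cc(OCc2ccc(OC)cc2)c1Br)(C(C)C)C(C)C | intermediate
6 | 3,5-dimethoxybenzonitrile | COc1cc(OC)cc(C#N)c1 | starting material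
7 | aryllithium from 5 (one bromine exchanged for lithium) | CC(C)[Si](OCc1c([Li])c(OCc2ccc(OC)cc2)cc(OCc2ccc(OC)cc2)c1Br)(C(C)C)C(C)C | intermediate (not isolated)
8 | [3-bromo-4,6-bis(4-methoxybenzyloxy)-2-(TIPS-oxymethyl)phenyl](3,5-dimethoxyphenyl)methanimine | N=C(c1cc(OC)cc(OC)c1)c1c(OCc2ccc(OC)cc2)cc(OCc2ccc(OC)cc2)c(Br)c1CO[Si](C(C)C)(C(C)C)C(C)C | intermediate (not isolated)
9 | hydrazone of [3-bromo-4,6-bis(4-methoxybenzyloxy)-2-(TIPS-oxymethyl)phenyl](3,5-dimethoxyphenyl)methanone | NN=C(c1cc(OC)cc(OC)c1)c1c(OCc2ccc(OC)cc2)cc(OCc2ccc(OC)cc2)c(Br)c1CO[Si](C(C)C)(C(C)C)C(C)C | intermediate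
10 | diaryldiazomethane corresponding to 9 | [N-]=[N+]=C(c1cc(OC)cc(OC)c1)c1c(OCc2ccc(OC)cc2)cc(OCc2ccc(OC)cc2)c(Br)c1CO[Si](C(C)C)(C(C)C)C(C)C | intermediate (not isolated)
11 | (2S,3R)-5-bromo-3-(3,5-dimethoxyphenyl)-6-(4-methoxybenzyloxy)-2-(4-methoxyphenyl)-4-(TIPS-oxymethyl)-2,3-dihydro-1-benzofuran (ring D closed, cis) | COc1ccc([C@H]2Oc3cc(OCc4ccc(OC)cc4)c(Br)c(CO[Si](C(C)C)(C(C)C)C(C)C)c3[C@H]2c2cc(OC)cc(OC)c2)cc1 | intermediate
12 | methyl bromoacetate | COC(=O)CBr | starting material
13 | methyl 2-[(2S,3R)-3-(3,5-dimethoxyphenyl)-6-(4-methoxybenzyloxy)-2-(4-methoxyphenyl)-4-(TIPS-oxymethyl)-2,3-dihydro-1-benzofuran-5-yl]acetate | COc1ccc([C@H]2Oc3cc(OCc4ccc(OC)cc4)c(CC(=O)OC)c(CO[Si](C(C)C)(C(C)C)C(C)C)c3[C@H]2c2cc(OC)cc(OC)c2)cc1 | intermediate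
14 | methyl 2-diazo-2-[(2S,3R)-benzofuran-5-yl]acetate derived from 13 (CH2 replaced by CN2) | COc1ccc([C@H]2Oc3cc(OCc4ccc(OC)cc4)c(C(=[N+]=[N-])C(=O)OC)c(CO[Si](C(C)C)(C(C)C)C(C)C)c3[C@H]2c2cc(OC)cc(OC)c2)cc1 | intermediate
15 | bis-dihydrofuran methyl ester: ring D cis (D2 S, D3 R), ring E cis (E2 R, E3 S), CO2Me on E3, CH2OTIPS on B5 | COc1ccc([C@H]2Oc3cc4c(c(CO[Si](C(C)C)(C(C)C)C(C)C)c3[C@H]2c2cc(OC)cc(OC)c2)[C@H](C(=O)OC)[C@H](c2ccc(OC)cc2)O4)cc1 | intermediate (not isolated)
16 | bis-dihydrofuran methyl ester: ring D cis (D2 S, D3 R), ring E trans (E2 R, E3 R) | COc1ccc([C@H]2Oc3cc4c(c(CO[Si](C(C)C)(C(C)C)C(C)C)c3[C@H]2c2cc(OC)cc(OC)c2)[C@@H](C(=O)OC)[C@H](c2ccc(OC)cc2)O4)cc1 | intermediate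
17 | aldehyde from 16 (CHO on E3; E2 R, E3 R) | COc1ccc([C@H]2Oc3cc4c(c(CO[Si](C(C)C)(C(C)C)C(C)C)c3[C@H]2c2cc(OC)cc(OC)c2)[C@@H](C=O)[C@H](c2ccc(OC)cc2)O4)cc1 | intermediate (not isolated)
18 | terminal alkyne (ethynyl on E3; E2 R, E3 R; ring D cis, D2 S, D3 R) | COc1ccc([C@H]2Oc3cc4c(c(CO[Si](C(C)C)(C(C)C)C(C)C)c3[C@H]2c2cc(OC)cc(OC)c2)[C@@H](C#C)[C@H](c2ccc(OC)cc2)O4)cc1 | intermediate
19 | all-trans alkyne (D2 R, D3 R, E2 R, E3 R), CH2OTIPS on B5 | COc1ccc([C@@H]2Oc3cc4c(c(CO[Si](C(C)C)(C(C)C)C(C)C)c3[C@H]2c2cc(OC)cc(OC)c2)[C@@H](C#C)[C@H](c2ccc(OC)cc2)O4)cc1 | intermediate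
20 | benzylic alcohol (CH2OH on B5; D2 R, D3 R, E2 R, E3 R) | COc1ccc([C@@H]2Oc3cc4c(c(CO)c3[C@H]2c2cc(OC)cc(OC)c2)[C@@H](C#C)[C@H](c2ccc(OC)cc2)O4)cc1 | intermediate
21 | benzylic bromide (CH2Br on B5; D2 R, D3 R, E2 R, E3 R) | COc1ccc([C@@H]2Oc3cc4c(c(CBr)c3[C@H]2c2cc(OC)cc(OC)c2)[C@@H](C#C)[C@H](c2ccc(OC)cc2)O4)cc1 | intermediate
22 | 2,4-dimethoxyphenylacetic acid | COc1ccc(CC(=O)O)c(OC)c1 | starting material
23 | (S)-4-benzyl-1,3-oxazolidin-2-one | O=C1N[C@@H](Cc2ccccc2)CO1 | starting material
24 | 2,4-dimethoxyphenylacetic pivalic anhydride | COc1ccc(CC(=O)OC(=O)C(C)(C)C)c(OC)c1 | intermediate (not isolated)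
25 | (S)-4-benzyl-3-[2-(2,4-dimethoxyphenyl)acetyl]-1,3-oxazolidin-2-one | COc1ccc(CC(=O)N2[C@@H](Cc3ccccc3)COC2=O)c(OC)c1 | intermediate
26 | sodium (Z)-enolate of 25 | COc1ccc(/C=C(\[O-])N2[C@@H](Cc3ccccc3)COC2=O)c(OC)c1.[Na+] | intermediate (not isolated)
27 | alkylated imide: B5–C7H2–C8H(2,4-dimethoxyphenyl)–C(=O)–N(auxiliary), C8 S | COc1ccc([C@@H]2Oc3cc4c(c(C[C@@H](c5ccc(OC)cc5OC)C(=O)N5[C@@H](Cc6ccccc6)COC5=O)c3[C@H]2c2cc(OC)cc(OC)c2)[C@@H](C#C)[C@H](c2ccc(OC)cc2)O4)cc1 | intermediate
28 | primary alcohol: C8 carries CH2OH (C8 S) | COc1ccc([C@@H]2Oc3cc4c(c(C[C@@H](c5ccc(OC)cc5OC)CO)c3[C@H]2c2cc(OC)cc(OC)c2)[C@@H](C#C)[C@H](c2ccc(OC)cc2)O4)cc1 | intermediate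
29 | aldehyde: C8 carries CHO (C8 S) | COc1ccc([C@@H]2Oc3cc4c(c(C[C@@H](c5ccc(OC)cc5OC)C=O)c3[C@H]2c2cc(OC)cc(OC)c2)[C@@H](C#C)[C@H](c2ccc(OC)cc2)O4)cc1 | intermediate
30 | enyne: C8 carries CH=CH2 (C8 R by CIP, same spatial arrangement), ethynyl on E3 | COc1ccc([C@@H]2Oc3cc4c(c(C[C@@H](c5ccc(OC)cc5OC)C=C)c3[C@H]2c2cc(OC)cc(OC)c2)[C@@H](C#C)[C@H](c2ccc(OC)cc2)O4)cc1 | intermediate
31 | diene: E3 carries C(=CH2)CO2Me (E3 S by CIP, same spatial arrangement), C8 carries vinyl (C8 R) | COc1ccc([C@@H]2Oc3cc4c(c(C[C@@H](c5ccc(OC)cc5OC)C=C)c3[C@H]2c2cc(OC)cc(OC)c2)[C@@H](C(=C)C(=O)OC)[C@H](c2ccc(OC)cc2)O4)cc1 | intermediate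
32 | cycloheptene methyl ester: C1=C6 alkene, CO2Me on C6 (D2 R, D3 R, E2 R, E3 S, C8 R) | COc1ccc([C@@H]2Oc3cc4c5c(c3[C@H]2c2cc(OC)cc(OC)c2)C[C@@H](c2ccc(OC)cc2OC)C=C(C(=O)OC)[C@H]5[C@H](c2ccc(OC)cc2)O4)cc1 | intermediate
33 | Weinreb amide: C(=O)N(Me)OMe on C6 | COc1ccc([C@@H]2Oc3cc4c5c(c3[C@H]2c2cc(OC)cc(OC)c2)C[C@@H](c2ccc(OC)cc2OC)C=C(C(=O)N(C)OC)[C@H]5[C@H](c2ccc(OC)cc2)O4)cc1 | intermediate (not isolated)
34 | methyl ketone: acetyl on C6 (D2 R, D3 R, E2 R, E3 S, C8 R) | COc1ccc([C@@H]2Oc3cc4c5c(c3[C@H]2c2cc(OC)cc(OC)c2)C[C@@H](c2ccc(OC)cc2OC)C=C(C(C)=O)[C@H]5[C@H](c2ccc(OC)cc2)O4)cc1 | intermediate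
35 | lithium enolate of 34 (methyl side) | COc1ccc([C@@H]2Oc3cc4c5c(c3[C@H]2c2cc(OC)cc(OC)c2)C[C@@H](c2ccc(OC)cc2OC)C=C(C(=C)O[Li])[C@H]5[C@H](c2ccc(OC)cc2)O4)cc1 | intermediate (not isolated)
36 | trifluoroacetyl ketone: C(=O)CH2C(=O)CF3 on C6 | COc1ccc([C@@H]2Oc3cc4c5c(c3[C@H]2c2cc(OC)cc(OC)c2)C[C@@H](c2ccc(OC)cc2OC)C=C(C(=O)CC(=O)C(F)(F)F)[C@H]5[C@H](c2ccc(OC)cc2)O4)cc1 | intermediate (not isolated)
37 | diazomethyl ketone: C(=O)CHN2 on C6 (D2 R, D3 R, E2 R, E3 S, C8 R) | COc1ccc([C@@H]2Oc3cc4c5c(c3[C@H]2c2cc(OC)cc(OC)c2)C[C@@H](c2ccc(OC)cc2OC)C=C(C(=O)C=[N+]=[N-])[C@H]5[C@H](c2ccc(OC)cc2)O4)cc1 | intermediate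
38 | ethoxyacetylene | CCOC#C | starting material
39 | vinylketene: CH=C=O on C6, stereocentres as in 37 | COc1ccc([C@@H]2Oc3cc4c5c(c3[C@H]2c2cc(OC)cc(OC)c2)C[C@@H](c2ccc(OC)cc2OC)C=C(C=C=O)[C@H]5[C@H](c2ccc(OC)cc2)O4)cc1 | intermediate (not isolated)
40 | 3-ethoxy-4-(cycloheptenyl)cyclobut-2-enone on C6 (new ring carbon unassigned, both epimers) | COc1ccc([C@@H]2Oc3cc4c5c(c3[C@H]2c2cc(OC)cc(OC)c2)C[C@@H](c2ccc(OC)cc2OC)C=C(C2C(=O)C=C2OCC)[C@H]5[C@H](c2ccc(OC)cc2)O4)cc1 | intermediate (not isolated)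
41 | dienylketene: CH=C(OEt)–CH=C=O on C6, C6 and ketenyl cis on the new alkene | COc1ccc([C@@H]2Oc3cc4c5c(c3[C@H]2c2cc(OC)cc(OC)c2)C[C@@H](c2ccc(OC)cc2OC)C=C(/C=C(OCC)\C=C=O)[C@H]5[C@H](c2ccc(OC)cc2)O4)cc1 | intermediate (not isolated)
42 | cyclohexa-2,4-dienone tautomer of 43 (C1 sp3, unassigned) | COc1ccc([C@@H]2Oc3cc4c5c(c3[C@H]2c2cc(OC)cc(OC)c2)C[C@@H](c2ccc(OC)cc2OC)C2C(=O)C=C(OCC)C=C2[C@H]5[C@H](c2ccc(OC)cc2)O4)cc1 | intermediate (not isolated)
43 | full skeleton as hexamethyl monoethyl ether: ring C has OH on C2 and OEt on C4 (D2 R, D3 R, E2 R, E3 R, C8 S) | COc1ccc([C@@H]2Oc3cc4c5c(c3[C@H]2c2cc(OC)cc(OC)c2)C[C@@H](c2ccc(OC)cc2OC)c2c(O)cc(OCC)cc2[C@H]5[C@H](c2ccc(OC)cc2)O4)cc1 | intermediate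
44 | CNP0154047.2 (D2 R, D3 R, E2 R, E3 R, C8 S) | Oc1ccc([C@@H]2Oc3cc4c5c(c3[C@H]2c2cc(O)cc(O)c2)C[C@@H](c2ccc(O)cc2O)c2c(O)cc(O)cc2[C@H]5[C@H](c2ccc(O)cc2)O4)cc1 | target

**Totals and risks**

Total step count: 23. Longest linear sequence: 22 steps (steps 1 to 12 and 14 to 23, from 1 to 44; step 13 is the side branch).

Steps most likely to fail:

Step 22. The six anisole-type rings may absorb the light in place of the diazo ketone, and the ketene may dimerise or be quenched before it meets the alkyne. The fallback makes the same vinylketene without light. It sets out from 37: a silver-catalysed Wolff rearrangement in the dark (PhCO2Ag, Et3N, THF/H2O) traps the ketene with water as the homologated acid F1; oxalyl chloride with catalytic DMF gives the acid chloride F2; slow addition of Et3N to F2 and 38 in toluene at 80 °C forms 39 by dehydrochlorination, which runs on through 40, 41 and 42. It comes back to the route at 43.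

Step 4. Attack of hydrazine at the imine carbon may be too slow, because both faces are screened by the two ortho substituents of ring B, and hydrolysis to the unreactive ketone may take over. The fallback functionalises the imine nitrogen instead of the carbon. It sets out from 8 (isolated after the methanol quench): N-nitrosation (N2O4, NaOAc, CH2Cl2, −30 °C) gives the N-nitroso ketimine F3, and reduction with LiAlH4 in Et2O at −78 °C gives the diazo compound directly. It comes back to the route at 10, which is then treated with Rh2(R-PTAD)4 alone.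

Step 6. Oxidative addition or transmetalation at the di-ortho-substituted, electron-rich bromide may stall, with reduction of the C–Br bond instead of coupling. The fallback builds the diazo ester from a keto ester. It sets out from 11: bromine–lithium exchange (t-BuLi, Et2O, −78 °C) gives the aryllithium F4, inverse addition to excess dimethyl oxalate gives the aryl glyoxylate F5, p-toluenesulfonyl hydrazide in MeOH gives the tosylhydrazone F6, and DBU in CH2Cl2 (Bamford–Stevens elimination of sulfinate) gives the diazo ester. It comes back to the route at 14.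

**Further compounds**

F1 | step 22 | homologated acid: CH2CO2H on C6, stereocentres as in 37 | COc1ccc([C@@H]2Oc3cc4c5c(c3[C@H]2c2cc(OC)cc(OC)c2)C[C@@H](c2ccc(OC)cc2OC)C=C(CC(=O)O)[C@H]5[C@H](c2ccc(OC)cc2)O4)cc1
F2 | step 22 | acid chloride: CH2COCl on C6 | COc1ccc([C@@H]2Oc3cc4c5c(c3[C@H]2c2cc(OC)cc(OC)c2)C[C@@H](c2ccc(OC)cc2OC)C=C(CC(Cl)=O)[C@H]5[C@H](c2ccc(OC)cc2)O4)cc1
F3 | step 4 | N-nitroso ketimine of 8 | O=NN=C(c1cc(OC)cc(OC)c1)c1c(OCc2ccc(OC)cc2)cc(OCc2ccc(OC)cc2)c(Br)c1CO[Si](C(C)C)(C(C)C)C(C)C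
F4 | step 6 | aryllithium from 11 (lithium on B4) | COc1ccc([C@H]2Oc3cc(OCc4ccc(OC)cc4)c([Li])c(CO[Si](C(C)C)(C(C)C)C(C)C)c3[C@H]2c2cc(OC)cc(OC)c2)cc1
F5 | step 6 | methyl aryl glyoxylate (C(=O)CO2Me on B4) | COc1ccc([C@H]2Oc3cc(OCc4ccc(OC)cc4)c(C(=O)C(=O)OC)c(CO[Si](C(C)C)(C(C)C)C(C)C)c3[C@H]2c2cc(OC)cc(OC)c2)cc1
F6 | step 6 | tosylhydrazone of F5 | COc1ccc([C@H]2Oc3cc(OCc4ccc(OC)cc4)c(C(=NNS(=O)(=O)c4ccc(C)cc4)C(=O)OC)c(CO[Si](C(C)C)(C(C)C)C(C)C)c3[C@H]2c2cc(OC)cc(OC)c2)cc1
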